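## Structural features

The target is numbered as 4,6-dioxatricyclo[5.4.0.0^{1,5}]undec-9-ene. A cyclohexene (C1, C7, C8, C9, C10, C11), an oxolane (C1, C2, C3, O4, C5) and an oxetane (C1, C5, O6, C7) all share the quaternary carbon C1. The oxetane is fused to the carbocycle along C1–C7 and to the oxolane along C1–C5, and C5 is an acetal carbon bound to both ring oxygens. The carbocycle carries a vinyl bromide (C10), a secondary allylic bromide (C8), a methyl-bearing tertiary ether carbon (C7) and a gem-dimethyl carbon (C11); C3 carries an isopropenyl group. Four of the five stereocentres are contiguous (C8–C7–C1–C5) and C3 lies one methylene away. Because both ring fusions must be cis, C7 and C5 follow from C1. The independent elements are therefore C1, C8 (bromine trans to O6) and C3 (isopropenyl on the face of C11, away from the oxetane). C11, C1 and C7 are three adjacent fully substituted carbons. The fragile groups are the strained oxetane acetal (acid), the allylic bromide next to it (ionisation, displacement), the isopropenyl group (electrophiles) and the vinyl bromide (low-valent metals, strong lithium bases). The real difficulty is the vicinal quaternary pair C1/C11 as a single enantiomer, followed by a late, acid-free closure of the acetal. The key step exploits C11: it sits in the six-membered ring between the bromine-bearing C10 and C1, the pattern left when a carbon nucleophile captures the tertiary end of a bromonium-activated prenyl group.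

## Logic of the disconnections

20 ⇒ 19. The C8–Br bond is cut. The allylic bromide is the most labile group and is best made last. Displacement with inversion of an alcohol that is cis to O6 gives the required trans arrangement. The gain is that a labile halide is replaced by a hydroxyl whose configuration is fixed ten steps earlier. The demand is a clean SN2 at a hindered allylic carbon without acid reaching the acetal.

19 ⇒ 18 ⇒ 17. After the O–Si bond, the O6–C5 bond is cut. It is the only oxetane bond that can be formed irreversibly from a hemiacetal under neutral conditions. The strained tricycle becomes a spiro lactol with ordinary groups. The tertiary oxygen must be cis to the lactol carbon. The oxygen on C8 is also cis and would close a five-membered acetal far more easily, so it must stay silylated until the oxetane exists. For that reason the silyl ether runs from 10 to 18 and the bromination follows the closure.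

17 ⇒ 16 ⇒ 15 ⇒ 14. The acetal carbon is taken back to a lactone, then the acyl–O4 bond and the C3–H bond are cut. C3 is insulated from the ring stereocentres by C2, so it is set by a chiral reduction catalyst on an enone. This removes the oxolane and the C3 stereocentre. The catalyst must tell isopropenyl from a branched CH2 group, and the lactone must close onto a very hindered ester.

14 ⇒ 13 ⇒ 12 ⇒ 11. The bond between the side-chain carbonyl and the isopropenyl carbon is cut, then the amide and the tert-butyl ester. The tert-butyl ester is the one carboxyl derivative that survives the base and the methyl nucleophile of the earlier steps and can be removed beside a methyl ester. Its acidolysis must spare the silyl ether.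

11 ⇒ 10 ⇒ 9. The C7–CH3 bond and the O–Si bond are cut. A ketone at C7 is what the cyclisation leaves. A methyl nucleophile entering anti to the neighbouring silyloxy group puts the new hydroxyl cis to it and cis to the ester, the face the oxetane needs. The demand is addition, not enolisation, at a hindered ketone.

9 ⇒ 8 ⇒ 7 ⇒ 6. The C8–O bond is cut and the C9=C10 double bond is returned to a saturated bromide. Removing the proton from the bromine-bearing carbon of 7 gives dienolate 8. Its hydroxylation at the α-carbon places oxygen at C8 and leaves the unsaturation next to bromine, so the sp3 bromide of 6 becomes the vinyl bromide with no new C–Br chemistry. Compound 7 comes from 6 by dehydrogenation. The demands are γ-deprotonation, α-attack and attack on the ester face.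

6 ⇒ 5. The C1–C11 bond and the C10–Br bond are cut together. This removes the ring, the vicinal quaternary pair and both stereocentres of 6, leaving an acyclic β-keto ester. The configuration was checked by mapping: the ester carbon of 6 becomes C5, the ketone carbon C7, the gem-dimethyl carbon C11 and the arm C2, so (1S) in 6 is C1 (S) in 20. The structures of 5 and 6 therefore needed no correction. The demand is an enzyme that accepts 5, picks one alkene face and lets carbon, not oxygen, capture the cation.

5 ⇒ 3 + 4 and 3 ⇒ 1 + 2. The bonds at the central and terminal carbons of the acetoacetate are cut. Both are standard enolate alkylations of commercial materials; the only demand is mono-alkylation at each stage.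

## Other disconnections considered

Alternative 1: The cut removes two C–O bonds on the carbocycle, the O6–C7 bond and a second C–O bond at C10, both from a bicyclic peroxide. Forward, the quaternary dienal A1 would add singlet oxygen (O2, light, tetraphenylporphyrin) in a [4+2] reaction to give endoperoxide A2. Base-induced isomerisation (Kornblum–DeLaMare type) would then lead to the γ-hydroxy enone A3.
- In its favour: the cycloaddition is textbook chemistry and the two oxygens are necessarily syn. The ring methyl, the gem-dimethyl group and the C7 oxygen come with the diene. The future C5 is already an aldehyde, so no methyl addition and no ester reduction are needed. On these points it is better than the chosen plan.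
- Against it: C10 receives an oxygen where a vinyl bromide is needed, and C8 receives nothing. Both bromines would have to be installed afterwards with a double-bond shift and with little control at C8. Face selection rests on the small difference between formyl and allyl on the quaternary carbon. The absolute configuration must come from a separate enantioselective allylation that creates a quaternary aldehyde. The allyl group must still be cut down and extended to the isopropenyl carbinol.
- Comparison: the late oxetane closure is the same problem in both plans (equal). The mechanism of the key step is more secure than the enzymatic cyclisation, but it sets no absolute stereochemistry and builds no C–Br bond. Step economy would be comparable at best, since the saving at the front is spent on the bromines.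

Alternative 2: The cut is the second C–CH3 bond of C11 together with the C8–O bond. Forward, Me2CuLi would add 1,6 to the spiro bromodienone A4, itself made by dearomatising an ortho-hydroxybenzoate. The bromodienolate would then be hydroxylated at the α-carbon by an N-sulfonyloxaziridine to give A5.
- In its favour: A5 already holds the spirolactone with the C3 stereocentre, the vinyl bromide and the C8 oxygen. It is the lactone analogue of 9, and from it only methyl addition, reduction, closure and bromination would remain. That is shorter than the nine steps from 9 to 20, so on convergence it is better. The dienolate hydroxylation is the same reaction type as step 5 (equal).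
- Against it: the cuprate must attack a fully substituted carbon flanked by the spiro quaternary carbon. Addition at the unsubstituted β-carbon, attack on the lactone and loss of the vinylic bromine by halogen–metal exchange all look easier. Spiro cyclohexa-2,4-dienones of this kind tend to dimerise by [4+2] addition. The dearomatisation must also set the spiro centre relative to C3.
- Comparison: here the quaternary pair comes from an intermolecular addition at the most hindered site, whereas the chosen plan uses an intramolecular capture in a chair. Absolute control would have to be imported with the side chain. Step economy would be better only if the 1,6-addition were selective.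

Alternative 3: The cut is the C3–O4 bond. Forward, zerovalent palladium (Pd2(dba)3 with a chiral diphosphine) would ionise the allylic methyl carbonate of acid A6. The carboxylate would close the γ-lactone at the internal allyl carbon to give A7, with the isopropenyl centre set by the ligand.
- In its favour: this is a well-understood catalytic asymmetric reaction that fixes C3 early and independently. On this one centre it is equal to or better than the reduction in step 11. The trans arrangement in A7 fits a later substitution at the α-carbon anti to isopropenyl to make C1.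
- Against it: the step builds none of the congested part. The carbocycle, both quaternary carbons, both bromines, the C7 carbinol and the acetal all remain. Every one of them would depend on relay from a single remote centre through an enolate. Closing the cyclohexene onto a bromoalkene is unfavourable.
- Comparison: structurally the chosen plan makes the ring, the quaternary pair and a C–Br bond in one step, while this one makes one C–O bond. Mechanistically this alternative is the safer single step. In step economy it is clearly the longer route.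

Key step: step 3

Assumption: a vanadium bromoperoxidase (wild type or evolved) that binds 5 and transfers bromine to the alkene face leading to (3S)-6 is taken to be identifiable by screening; its facial preference cannot be predicted.

## Route

Step 1
Reactants: 1 methyl acetoacetate; 2 prenyl bromide (1-bromo-3-methylbut-2-ene)
Product: 3 methyl 7-methyl-3-oxooct-6-enoate
Conditions: NaH, THF, 0 °C; n-BuLi, 0 °C; then 2, 0 → 25 °C
Reagents that add atoms: none
Why: γ-Alkylation of the acetoacetate dianion: the more basic terminal carbanion displaces the primary allylic bromide (SN2) while the central enolate stays protected as its salt.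

Step 2
Reactants: 3 methyl 7-methyl-3-oxooct-6-enoate; 4 tert-butyl bromoacetate
Product: 5 methyl 2-(2-tert-butoxy-2-oxoethyl)-7-methyl-3-oxooct-6-enoate (racemic)
Conditions: NaH (1.0 equiv), THF, 0 °C; then 4, 0 → 25 °C
Reagents that add atoms: none
Why: C-Alkylation of the stabilised β-keto ester enolate by an α-bromo ester (SN2); one equivalent of base and electrophile limits dialkylation. The new centre is racemic and is erased by enolisation in step 3.

Step 3
Reactants: 5 methyl 2-(2-tert-butoxy-2-oxoethyl)-7-methyl-3-oxooct-6-enoate (racemic)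
Product: 6 methyl (1S,3S)-3-bromo-1-(2-tert-butoxy-2-oxoethyl)-2,2-dimethyl-6-oxocyclohexane-1-carboxylate
Conditions: vanadium-dependent bromoperoxidase (vanadate cofactor, Na3VO4), KBr, H2O2 (slow addition), MES buffer pH 6.5, 30 % t-BuOH, 25 °C
Reagents that add atoms: potassium bromide, [K+].[Br-]
Why: Proposed new method: the peroxovanadate centre oxidises bromide with H2O2 to an enzyme-held bromonium equivalent that adds to C6=C7 of 5, the only trisubstituted alkene, with bromine on C6 and positive charge on the gem-dimethyl carbon C7 (Markovnikov), and the enol carbon C2 captures that charge; the closest known reaction type is the haloperoxidase-mediated bromonium cyclisation of acyclic terpenes, and its reagent form with a bromosulfonium salt, which are terminated by an alkene or a hydroxyl and not by an enol carbon. The one ring closes in a 6-endo-trig mode with respect to the activated alkene (enol-endo with respect to the nucleophile) through a chair in which the C2–C7 bond forms anti to bromine. The bromine-bearing centre (3S) is controlled by the enzyme's choice of alkene face, the only source of absolute configuration in the route. The quaternary centre (1S) is relayed from it: the hydrogen-bonded Z-enol holds the ester syn to the enol oxygen, so in the chair the ester becomes equatorial and cis to the equatorial bromine while the CH2CO2t-Bu arm becomes axial. The step needs alkene bromination to outrun bromination of the enol carbon, carbon capture to outrun capture by the ketone oxygen (cyclic enol ether), and one alkene face. The substrate supports the first by its low enol content and its lipophilic prenyl terminus, and the second by the chair in which C2 is the nucleophilic end of the enol; the third rests on the enzyme alone. The racemic centre of 5 does not matter because it is planar in the enol.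

Step 4
Reactants: 6 methyl (1S,3S)-3-bromo-1-(2-tert-butoxy-2-oxoethyl)-2,2-dimethyl-6-oxocyclohexane-1-carboxylate
Product: 7 methyl (1S,5S)-5-bromo-1-(2-tert-butoxy-2-oxoethyl)-6,6-dimethyl-2-oxocyclohex-3-ene-1-carboxylate
Conditions: IBX, 4-methoxypyridine N-oxide, DMSO, 25 °C
Reagents that add atoms: none
Why: Hypervalent-iodine dehydrogenation of a ketone to the enone; only one α-carbon can enolise because the other is quaternary. The base-free room-temperature conditions leave the secondary bromide alone and avoid the enolate that could close a cyclopropane onto it.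

Step 5
Reactants: 7 methyl (1S,5S)-5-bromo-1-(2-tert-butoxy-2-oxoethyl)-6,6-dimethyl-2-oxocyclohex-3-ene-1-carboxylate
Product: 9 methyl (1S,5R)-3-bromo-1-(2-tert-butoxy-2-oxoethyl)-5-hydroxy-2,2-dimethyl-6-oxocyclohex-3-ene-1-carboxylate, via potassium dienolate 8 (not isolated)
Conditions: KN(SiMe3)2 (1.05 equiv), THF, −78 °C; then 2-(phenylsulfonyl)-3-phenyloxaziridine, −78 °C; aq. NH4Cl at −78 °C
Reagents that add atoms: 2-(phenylsulfonyl)-3-phenyloxaziridine, O=S(=O)(c1ccccc1)N1OC1c1ccccc1
Why: The proton on the bromine-bearing γ-carbon is by far the most acidic, and its removal turns that centre into the vinyl bromide of extended enolate 8. Electrophilic oxygen transfer from the N-sulfonyloxaziridine then occurs at the α-carbon, the kinetic site of metal dienolates. The potassium is chelated by the in-plane ester and the larger CH2CO2t-Bu arm sits pseudoaxial, so attack anti to the arm gives the hydroxyl cis to the ester (5R).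

Step 6
Reactants: 9 methyl (1S,5R)-3-bromo-1-(2-tert-butoxy-2-oxoethyl)-5-hydroxy-2,2-dimethyl-6-oxocyclohex-3-ene-1-carboxylate
Product: 10 methyl (1S,5R)-3-bromo-1-(2-tert-butoxy-2-oxoethyl)-5-[(tert-butyldimethylsilyl)oxy]-2,2-dimethyl-6-oxocyclohex-3-ene-1-carboxylate
Conditions: TBSOTf, 2,6-lutidine, CH2Cl2, −78 °C
Reagents that add atoms: tert-butyldimethylsilyl trifluoromethanesulfonate, CC(C)(C)[Si](C)(C)OS(=O)(=O)C(F)(F)F
Why: Silylation of a hindered secondary alcohol with a silyl triflate and a non-nucleophilic base. It stops the α-ketol from drifting into conjugation and blocks the oxygen that would otherwise capture the lactol carbon in step 13.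

Step 7
Reactants: 10 methyl (1S,5R)-3-bromo-1-(2-tert-butoxy-2-oxoethyl)-5-[(tert-butyldimethylsilyl)oxy]-2,2-dimethyl-6-oxocyclohex-3-ene-1-carboxylate
Product: 11 methyl (1S,5R,6S)-3-bromo-1-(2-tert-butoxy-2-oxoethyl)-5-[(tert-butyldimethylsilyl)oxy]-6-hydroxy-2,2,6-trimethylcyclohex-3-ene-1-carboxylate
Conditions: MeLi, CeCl3, THF, −78 °C
Reagents that add atoms: methyllithium, [Li]C
Why: Organocerium 1,2-addition, which adds to hindered enolisable ketones where a Grignard reagent would deprotonate. Methyl enters anti to the bulky, electronegative silyloxy group (polar Felkin–Anh), so the new hydroxyl is cis to it and to the ester (6S). The tert-butyl ester and the neopentyl methyl ester are not attacked at −78 °C.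

Step 8
Reactants: 11 methyl (1S,5R,6S)-3-bromo-1-(2-tert-butoxy-2-oxoethyl)-5-[(tert-butyldimethylsilyl)oxy]-6-hydroxy-2,2,6-trimethylcyclohex-3-ene-1-carboxylate
Product: 12 2-[(1S,5R,6S)-3-bromo-5-[(tert-butyldimethylsilyl)oxy]-6-hydroxy-1-(methoxycarbonyl)-2,2,6-trimethylcyclohex-3-en-1-yl]acetic acid
Conditions: 85 % aq. H3PO4, PhMe, 25 °C
Reagents that add atoms: none
Why: Acidolysis of the tert-butyl ester by alkyl–oxygen cleavage through the tert-butyl cation. Aqueous phosphoric acid is mild enough to leave the silyl ether, the methyl ester and the tertiary alcohol.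

Step 9
Reactants: 12 2-[(1S,5R,6S)-3-bromo-5-[(tert-butyldimethylsilyl)oxy]-6-hydroxy-1-(methoxycarbonyl)-2,2,6-trimethylcyclohex-3-en-1-yl]acetic acid
Product: 13 methyl (1S,5R,6S)-3-bromo-5-[(tert-butyldimethylsilyl)oxy]-6-hydroxy-1-{2-[methoxy(methyl)amino]-2-oxoethyl}-2,2,6-trimethylcyclohex-3-ene-1-carboxylate
Conditions: MeNH(OMe)·HCl, EDC·HCl, HOBt, i-Pr2NEt, CH2Cl2, 0 → 25 °C
Reagents that add atoms: N,O-dimethylhydroxylamine hydrochloride, CNOC.Cl
Why: Carbodiimide amide coupling through the hydroxybenzotriazole active ester; the amine outcompetes the hindered tertiary hydroxyl.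

Step 10
Reactants: 13 methyl (1S,5R,6S)-3-bromo-5-[(tert-butyldimethylsilyl)oxy]-6-hydroxy-1-{2-[methoxy(methyl)amino]-2-oxoethyl}-2,2,6-trimethylcyclohex-3-ene-1-carboxylate
Product: 14 methyl (1S,5R,6S)-3-bromo-5-[(tert-butyldimethylsilyl)oxy]-6-hydroxy-2,2,6-trimethyl-1-(3-methyl-2-oxobut-3-en-1-yl)cyclohex-3-ene-1-carboxylate
Conditions: CH2=C(Me)MgBr (3.5 equiv), THF, −20 → 0 °C; aq. NH4Cl
Reagents that add atoms: isopropenylmagnesium bromide, CC(=C)[Mg]Br
Why: Weinreb ketone synthesis: the chelated tetrahedral intermediate holds until work-up, so the enone is released only on quenching. The first equivalent is consumed by the tertiary hydroxyl, and the neopentyl methyl ester is too hindered to react.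

Step 11
Reactants: 14 methyl (1S,5R,6S)-3-bromo-5-[(tert-butyldimethylsilyl)oxy]-6-hydroxy-2,2,6-trimethyl-1-(3-methyl-2-oxobut-3-en-1-yl)cyclohex-3-ene-1-carboxylate
Product: 16 (3R,5S,9R,10S)-7-bromo-9-[(tert-butyldimethylsilyl)oxy]-10-hydroxy-6,6,10-trimethyl-3-(prop-1-en-2-yl)-2-oxaspiro[4.5]dec-7-en-1-one, via hydroxy ester 15 (not isolated)
Conditions: (S)-Me-CBS oxazaborolidine (0.3 equiv), catecholborane, PhMe, −78 °C; MeOH; then PPTS (cat.), PhMe, 50 °C
Reagents that add atoms: none
Why: Corey–Bakshi–Shibata reduction: the ketone binds the catalyst boron with the α-branched isopropenyl group as the large substituent, and hydride is delivered to the face that gives the (R)-carbinol by 1,2-reduction. The γ-hydroxy ester 15 then lactonises (5-exo-trig), helped by the gem-disubstitution at the spiro carbon; the silylated ring oxygen cannot compete.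

Step 12
Reactants: 16 (3R,5S,9R,10S)-7-bromo-9-[(tert-butyldimethylsilyl)oxy]-10-hydroxy-6,6,10-trimethyl-3-(prop-1-en-2-yl)-2-oxaspiro[4.5]dec-7-en-1-one
Product: 17 (3R,5S,9R,10S)-7-bromo-9-[(tert-butyldimethylsilyl)oxy]-6,6,10-trimethyl-3-(prop-1-en-2-yl)-2-oxaspiro[4.5]dec-7-ene-1,10-diol (lactol, both C1 epimers)
Conditions: i-Bu2AlH (3 equiv), CH2Cl2, −78 °C; aq. KNaC4H4O6 (tartrate)
Reagents that add atoms: none
Why: Partial reduction of a γ-lactone to the lactol; the aluminium hemiacetal is stable at −78 °C and the hindered spiro position prevents over-reduction. One equivalent is consumed by the tertiary hydroxyl.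

Step 13
Reactants: 17 (3R,5S,9R,10S)-7-bromo-9-[(tert-butyldimethylsilyl)oxy]-6,6,10-trimethyl-3-(prop-1-en-2-yl)-2-oxaspiro[4.5]dec-7-ene-1,10-diol
Product: 18 tert-butyl{[(1S,3R,5S,7S,8R)-10-bromo-7,11,11-trimethyl-3-(prop-1-en-2-yl)-4,6-dioxatricyclo[5.4.0.0^{1,5}]undec-9-en-8-yl]oxy}dimethylsilane
Conditions: PPh3, DIAD, PhMe, 0 → 25 °C
Reagents that add atoms: none
Why: Mitsunobu-type cyclodehydration of a β-hydroxy lactol: the acidic, unhindered lactol hydroxyl becomes the anomeric oxyphosphonium, which ionises with help from the ring oxygen and is captured by the cis tertiary hydroxyl in a 4-exo closure. The medium is neutral, so the product acetal is not reopened, and the quaternary neighbour has no hydrogen to eliminate. The acetal configuration (5S) is fixed by the cis ring fusion.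

Step 14
Reactants: 18 tert-butyl{[(1S,3R,5S,7S,8R)-10-bromo-7,11,11-trimethyl-3-(prop-1-en-2-yl)-4,6-dioxatricyclo[5.4.0.0^{1,5}]undec-9-en-8-yl]oxy}dimethylsilane
Product: 19 (1S,3R,5S,7S,8R)-10-bromo-7,11,11-trimethyl-3-(prop-1-en-2-yl)-4,6-dioxatricyclo[5.4.0.0^{1,5}]undec-9-en-8-ol
Conditions: Bu4NF, THF, 0 → 25 °C
Reagents that add atoms: none
Why: Fluoride cleavage of the silyl ether; the basic, non-acidic medium is tolerated by the oxetane acetal and the vinyl bromide.

Step 15
Reactants: 19 (1S,3R,5S,7S,8R)-10-bromo-7,11,11-trimethyl-3-(prop-1-en-2-yl)-4,6-dioxatricyclo[5.4.0.0^{1,5}]undec-9-en-8-ol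
Product: 20 (1S,3R,5S,7S,8S)-8,10-dibromo-7,11,11-trimethyl-3-(prop-1-en-2-yl)-4,6-dioxatricyclo[5.4.0.0^{1,5}]undec-9-ene (CNP0141320.1)
Conditions: CBr4, PPh3, 2,6-lutidine, CH2Cl2, 0 °C
Reagents that add atoms: carbon tetrabromide, BrC(Br)(Br)Br
Why: Appel reaction: bromide displaces the alkoxyphosphonium with inversion (SN2), giving (8S) with bromine trans to O6. The oxetane oxygen is cis to the leaving group and cannot participate, no β-hydrogen is available for elimination, and lutidine buffers traces of acid.

## Compound list

1 | methyl acetoacetate | COC(=O)CC(C)=O | starting material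
2 | prenyl bromide (1-bromo-3-methylbut-2-ene) | CC(C)=CCBr | starting material
3 | methyl 7-methyl-3-oxooct-6-enoate | COC(=O)CC(=O)CCC=C(C)C | intermediate
4 | tert-butyl bromoacetate | CC(C)(C)OC(=O)CBr | starting material
5 | methyl 2-(2-tert-butoxy-2-oxoethyl)-7-methyl-3-oxooct-6-enoate (racemic) | COC(=O)C(CC(=O)OC(C)(C)C)C(=O)CCC=C(C)C | intermediate
6 | methyl (1S,3S)-3-bromo-1-(2-tert-butoxy-2-oxoethyl)-2,2-dimethyl-6-oxocyclohexane-1-carboxylate | COC(=O)[C@@]1(CC(=O)OC(C)(C)C)C(C)(C)[C@@H](Br)CCC1=O | intermediate
7 | methyl (1S,5S)-5-bromo-1-(2-tert-butoxy-2-oxoethyl)-6,6-dimethyl-2-oxocyclohex-3-ene-1-carboxylate | COC(=O)[C@@]1(CC(=O)OC(C)(C)C)C(C)(C)[C@@H](Br)C=CC1=O | intermediate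
8 | potassium (6S)-4-bromo-6-(2-tert-butoxy-2-oxoethyl)-6-(methoxycarbonyl)-5,5-dimethylcyclohexa-1,3-dien-1-olate | COC(=O)[C@@]1(CC(=O)OC(C)(C)C)C(C)(C)C(Br)=CC=C1[O-].[K+] | intermediate (not isolated)
9 | methyl (1S,5R)-3-bromo-1-(2-tert-butoxy-2-oxoethyl)-5-hydroxy-2,2-dimethyl-6-oxocyclohex-3-ene-1-carboxylate | COC(=O)[C@@]1(CC(=O)OC(C)(C)C)C(C)(C)C(Br)=C[C@@H](O)C1=O | intermediate
10 | methyl (1S,5R)-3-bromo-1-(2-tert-butoxy-2-oxoethyl)-5-[(tert-butyldimethylsilyl)oxy]-2,2-dimethyl-6-oxocyclohex-3-ene-1-carboxylate | COC(=O)[C@@]1(CC(=O)OC(C)(C)C)C(C)(C)C(Br)=C[C@@H](O[Si](C)(C)C(C)(C)C)C1=O | intermediate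
11 | methyl (1S,5R,6S)-3-bromo-1-(2-tert-butoxy-2-oxoethyl)-5-[(tert-butyldimethylsilyl)oxy]-6-hydroxy-2,2,6-trimethylcyclohex-3-ene-1-carboxylate | COC(=O)[C@@]1(CC(=O)OC(C)(C)C)C(C)(C)C(Br)=C[C@@H](O[Si](C)(C)C(C)(C)C)[C@@]1(C)O | intermediate
12 | 2-[(1S,5R,6S)-3-bromo-5-[(tert-butyldimethylsilyl)oxy]-6-hydroxy-1-(methoxycarbonyl)-2,2,6-trimethylcyclohex-3-en-1-yl]acetic acid | COC(=O)[C@@]1(CC(=O)O)C(C)(C)C(Br)=C[C@@H](O[Si](C)(C)C(C)(C)C)[C@@]1(C)O | intermediate
13 | methyl (1S,5R,6S)-3-bromo-5-[(tert-butyldimethylsilyl)oxy]-6-hydroxy-1-{2-[methoxy(methyl)amino]-2-oxoethyl}-2,2,6-trimethylcyclohex-3-ene-1-carboxylate | COC(=O)[C@@]1(CC(=O)N(C)OC)C(C)(C)C(Br)=C[C@@H](O[Si](C)(C)C(C)(C)C)[C@@]1(C)O | intermediate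
14 | methyl (1S,5R,6S)-3-bromo-5-[(tert-butyldimethylsilyl)oxy]-6-hydroxy-2,2,6-trimethyl-1-(3-methyl-2-oxobut-3-en-1-yl)cyclohex-3-ene-1-carboxylate | COC(=O)[C@@]1(CC(=O)C(C)=C)C(C)(C)C(Br)=C[C@@H](O[Si](C)(C)C(C)(C)C)[C@@]1(C)O | intermediate
15 | methyl (1S,5R,6S)-3-bromo-5-[(tert-butyldimethylsilyl)oxy]-6-hydroxy-1-[(2R)-2-hydroxy-3-methylbut-3-en-1-yl]-2,2,6-trimethylcyclohex-3-ene-1-carboxylate | COC(=O)[C@@]1(C[C@@H](O)C(C)=C)C(C)(C)C(Br)=C[C@@H](O[Si](C)(C)C(C)(C)C)[C@@]1(C)O | intermediate (not isolated)
16 | (3R,5S,9R,10S)-7-bromo-9-[(tert-butyldimethylsilyl)oxy]-10-hydroxy-6,6,10-trimethyl-3-(prop-1-en-2-yl)-2-oxaspiro[4.5]dec-7-en-1-one | C=C(C)[C@H]1C[C@@]2(C(=O)O1)[C@](C)(O)[C@H](O[Si](C)(C)C(C)(C)C)C=C(Br)C2(C)C | intermediate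
17 | (3R,5S,9R,10S)-7-bromo-9-[(tert-butyldimethylsilyl)oxy]-6,6,10-trimethyl-3-(prop-1-en-2-yl)-2-oxaspiro[4.5]dec-7-ene-1,10-diol (both C1 epimers) | C=C(C)[C@H]1C[C@@]2(C(O)O1)[C@](C)(O)[C@H](O[Si](C)(C)C(C)(C)C)C=C(Br)C2(C)C | intermediate
18 | tert-butyl{[(1S,3R,5S,7S,8R)-10-bromo-7,11,11-trimethyl-3-(prop-1-en-2-yl)-4,6-dioxatricyclo[5.4.0.0^{1,5}]undec-9-en-8-yl]oxy}dimethylsilane | C=C(C)[C@H]1C[C@@]23[C@@H](O1)O[C@]2(C)[C@H](O[Si](C)(C)C(C)(C)C)C=C(Br)C3(C)C | intermediate
19 | (1S,3R,5S,7S,8R)-10-bromo-7,11,11-trimethyl-3-(prop-1-en-2-yl)-4,6-dioxatricyclo[5.4.0.0^{1,5}]undec-9-en-8-ol | C=C(C)[C@H]1C[C@@]23[C@@H](O1)O[C@]2(C)[C@H](O)C=C(Br)C3(C)C | intermediate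
20 | (1S,3R,5S,7S,8S)-8,10-dibromo-7,11,11-trimethyl-3-(prop-1-en-2-yl)-4,6-dioxatricyclo[5.4.0.0^{1,5}]undec-9-ene | C=C(C)[C@H]1C[C@@]23[C@@H](O1)O[C@]2(C)[C@@H](Br)C=C(Br)C3(C)C | target

## Step count and least certain steps

Total step count: 15. Longest linear sequence: 15 steps (from 1).

Step 3 (key step). The bromonium equivalent may leave the enzyme as free hypobromite and brominate without facial control. The enol carbon itself may be brominated, which is the usual behaviour of these enzymes toward 1,3-dicarbonyl enols. The cation may also be captured by the ketone oxygen, giving a cyclic enol ether. Fallback with known chemistry, from 5: halonium cyclisation with the bromosulfonium salt Et2SBr·SbCl5Br (MeNO2, −25 °C) should give racemic 6, that is 6 together with its enantiomer, methyl (1R,3R)-3-bromo-1-(2-tert-butoxy-2-oxoethyl)-2,2-dimethyl-6-oxocyclohexane-1-carboxylate F1. The two are separated by preparative chromatography on a chiral stationary phase, and the route is rejoined at 6.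

Step 5. Deprotonation may occur at the arm CH2 instead of the γ-carbon, followed by intramolecular conjugate addition. Oxygen may be delivered to the arm face. The ketol may isomerise into conjugation under the basic conditions. Fallback, from 7: soft enolisation with TBSOTf and Et3N (CH2Cl2, 0 °C) gives the silyl dienol ether, methyl (1S)-5-bromo-1-(2-tert-butoxy-2-oxoethyl)-2-[(tert-butyldimethylsilyl)oxy]-6,6-dimethylcyclohexa-2,4-diene-1-carboxylate F2. Rubottom oxidation (mCPBA, NaHCO3, CH2Cl2, −20 °C) with silyl migration should then give the silyl ether directly; attack at the remote bromoalkene is disfavoured by the bromine and the neighbouring gem-dimethyl group. This avoids strong base and free ketol and rejoins at 10.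

Step 7. Facial selectivity may be poor because the arm lies on the face the methyl must use, and enolisation of the hindered ketone may compete. Fallback, from 7, delivering both oxygens in one suprafacial event anti to the arm:
- KN(SiMe3)2 and PhNTf2 give the dienyl triflate, methyl (1S)-5-bromo-1-(2-tert-butoxy-2-oxoethyl)-6,6-dimethyl-2-{[(trifluoromethyl)sulfonyl]oxy}cyclohexa-2,4-diene-1-carboxylate F3.
- Me2CuLi (THF, −20 °C) replaces the triflate and gives the methyl diene, methyl (1R)-5-bromo-1-(2-tert-butoxy-2-oxoethyl)-2,6,6-trimethylcyclohexa-2,4-diene-1-carboxylate F4.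
- OsO4 (cat.) with N-methylmorpholine N-oxide dihydroxylates the electron-rich trisubstituted alkene to the cis-diol, methyl (1S,5R,6S)-3-bromo-1-(2-tert-butoxy-2-oxoethyl)-5,6-dihydroxy-2,2,6-trimethylcyclohex-3-ene-1-carboxylate F5.
- TBSOTf and 2,6-lutidine at −78 °C silylate the secondary hydroxyl only, rejoining at 11.

Step 13. The anomeric oxyphosphonium may be captured by the hydrazide anion instead of the hindered tertiary hydroxyl. Fragmentation of the oxocarbenium ion (cleavage of the bond between the spiro carbon and the carbinol carbon) may outrun four-membered ring closure. Fallback, from 17: PhSSPh and PBu3 convert the lactol into the phenyl thioacetal, (3R,5S,9R,10S)-7-bromo-9-[(tert-butyldimethylsilyl)oxy]-6,6,10-trimethyl-1-(phenylsulfanyl)-3-(prop-1-en-2-yl)-2-oxaspiro[4.5]dec-7-en-10-ol F6, an isolable donor. S-Methylation with MeOTf in the presence of 2,6-di-tert-butyl-4-methylpyridine (CH2Cl2, 4 Å sieves, −40 °C) then triggers intramolecular O-glycosylation under acid-free conditions, rejoining at 18.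

Step 15. Bromophosphonium species or traces of HBr may open the oxetane acetal. Ionisation at the hindered allylic carbon may cause loss of configuration or a skeletal shift. Fallback, from 16, installing bromine before the acetal exists and closing the oxetane last:
- Bu4NF gives the diol lactone, (3R,5S,9R,10S)-7-bromo-9,10-dihydroxy-6,6,10-trimethyl-3-(prop-1-en-2-yl)-2-oxaspiro[4.5]dec-7-en-1-one F7.
- SOCl2 and Et3N give the cyclic sulfite of F7 (both sulfur epimers) F8, which ties up the tertiary oxygen.
- LiBr (DMF, 60 °C) opens the sulfite at the allylic carbon with inversion; aqueous work-up gives the bromohydrin lactone, (3R,5S,9S,10S)-7,9-dibromo-10-hydroxy-6,6,10-trimethyl-3-(prop-1-en-2-yl)-2-oxaspiro[4.5]dec-7-en-1-one F9. The lactone tolerates the forcing conditions that the acetal would not.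
- i-Bu2AlH at −78 °C gives the bromo lactol, (3R,5S,9S,10S)-7,9-dibromo-6,6,10-trimethyl-3-(prop-1-en-2-yl)-2-oxaspiro[4.5]dec-7-ene-1,10-diol F10.
- PPh3 and DIAD close the oxetane as in step 13, arriving at 20.

## Further compounds

F1 | step 3 | methyl (1R,3R)-3-bromo-1-(2-tert-butoxy-2-oxoethyl)-2,2-dimethyl-6-oxocyclohexane-1-carboxylate (enantiomer of 6) | COC(=O)[C@]1(CC(=O)OC(C)(C)C)C(C)(C)[C@H](Br)CCC1=O
F2 | step 5 | methyl (1S)-5-bromo-1-(2-tert-butoxy-2-oxoethyl)-2-[(tert-butyldimethylsilyl)oxy]-6,6-dimethylcyclohexa-2,4-diene-1-carboxylate | COC(=O)[C@@]1(CC(=O)OC(C)(C)C)C(C)(C)C(Br)=CC=C1O[Si](C)(C)C(C)(C)C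
F3 | step 7 | methyl (1S)-5-bromo-1-(2-tert-butoxy-2-oxoethyl)-6,6-dimethyl-2-{[(trifluoromethyl)sulfonyl]oxy}cyclohexa-2,4-diene-1-carboxylate | COC(=O)[C@@]1(CC(=O)OC(C)(C)C)C(C)(C)C(Br)=CC=C1OS(=O)(=O)C(F)(F)F
F4 | step 7 | methyl (1R)-5-bromo-1-(2-tert-butoxy-2-oxoethyl)-2,6,6-trimethylcyclohexa-2,4-diene-1-carboxylate | COC(=O)[C@@]1(CC(=O)OC(C)(C)C)C(C)(C)C(Br)=CC=C1C
F5 | step 7 | methyl (1S,5R,6S)-3-bromo-1-(2-tert-butoxy-2-oxoethyl)-5,6-dihydroxy-2,2,6-trimethylcyclohex-3-ene-1-carboxylate | COC(=O)[C@@]1(CC(=O)OC(C)(C)C)C(C)(C)C(Br)=C[C@@H](O)[C@@]1(C)O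
F6 | step 13 | (3R,5S,9R,10S)-7-bromo-9-[(tert-butyldimethylsilyl)oxy]-6,6,10-trimethyl-1-(phenylsulfanyl)-3-(prop-1-en-2-yl)-2-oxaspiro[4.5]dec-7-en-10-ol (both C1 epimers) | C=C(C)[C@H]1C[C@@]2(C(Sc3ccccc3)O1)[C@](C)(O)[C@H](O[Si](C)(C)C(C)(C)C)C=C(Br)C2(C)C
F7 | step 15 | (3R,5S,9R,10S)-7-bromo-9,10-dihydroxy-6,6,10-trimethyl-3-(prop-1-en-2-yl)-2-oxaspiro[4.5]dec-7-en-1-one | C=C(C)[C@H]1C[C@@]2(C(=O)O1)[C@](C)(O)[C@H](O)C=C(Br)C2(C)C
F8 | step 15 | cyclic sulfite of F7 (9,10-O-sulfinyl derivative, both sulfur epimers) | C=C(C)[C@H]1C[C@@]2(C(=O)O1)[C@]3(C)OS(=O)O[C@@H]3C=C(Br)C2(C)C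
F9 | step 15 | (3R,5S,9S,10S)-7,9-dibromo-10-hydroxy-6,6,10-trimethyl-3-(prop-1-en-2-yl)-2-oxaspiro[4.5]dec-7-en-1-one | C=C(C)[C@H]1C[C@@]2(C(=O)O1)[C@](C)(O)[C@@H](Br)C=C(Br)C2(C)C
F10 | step 15 | (3R,5S,9S,10S)-7,9-dibromo-6,6,10-trimethyl-3-(prop-1-en-2-yl)-2-oxaspiro[4.5]dec-7-ene-1,10-diol (both C1 epimers) | C=C(C)[C@H]1C[C@@]2(C(O)O1)[C@](C)(O)[C@@H](Br)C=C(Br)C2(C)C
A1 | alternative 1 | 2,6,6-trimethyl-1-(prop-2-en-1-yl)cyclohexa-2,4-diene-1-carbaldehyde (configuration as in the SMILES) | O=C[C@@]1(CC=C)C(C)(C)C=CC=C1C
A2 | alternative 1 | 1,8,8-trimethyl-7-(prop-2-en-1-yl)-2,3-dioxabicyclo[2.2.2]oct-5-ene-7-carbaldehyde (configuration as in the SMILES) | O=C[C@@]1(CC=C)C(C)(C)[C@H]2OO[C@]1(C)C=C2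
A3 | alternative 1 | 2-hydroxy-2,6,6-trimethyl-5-oxo-1-(prop-2-en-1-yl)cyclohex-3-ene-1-carbaldehyde (configuration as in the SMILES) | O=C[C@@]1(CC=C)C(C)(C)C(=O)C=C[C@@]1(C)O
A4 | alternative 2 | 9-bromo-10-methyl-3-(prop-1-en-2-yl)-2-oxaspiro[4.5]deca-7,9-diene-1,6-dione (configuration as in the SMILES) | C=C(C)[C@H]1C[C@@]2(C(=O)O1)C(=O)C=CC(Br)=C2C
A5 | alternative 2 | 9-bromo-7-hydroxy-10,10-dimethyl-3-(prop-1-en-2-yl)-2-oxaspiro[4.5]dec-8-ene-1,6-dione (configuration as in the SMILES) | C=C(C)[C@H]1C[C@@]2(C(=O)O1)C(=O)[C@H](O)C=C(Br)C2(C)C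
A6 | alternative 3 | (E)-6-[(methoxycarbonyl)oxy]-5-methyl-2-(2-methylbut-3-en-2-yl)hex-4-enoic acid (racemic at C2) | C=CC(C)(C)C(C/C=C(\C)COC(=O)OC)C(=O)O
A7 | alternative 3 | trans-3-(2-methylbut-3-en-2-yl)-5-(prop-1-en-2-yl)oxolan-2-one (configuration as in the SMILES) | C=C(C)[C@H]1C[C@@H](C(=O)O1)C(C)(C)C=C
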